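**Retrosynthetic overview**

- Last C–C bond: C11–C12, by Heck union of an East C1–C11 (E)-vinyl iodide (tetrahydrofuran already in place) with a West C12–C19 triene-lactone; then C8–OH to ketone and C1 acetal to aldehyde.
- East: the tetrahydrofuran ring is made first, by a visible-light alkoxy-radical 5-exo cyclisation that forms the C3–O bond and the quaternary centre (key step). Its precursor comes from (S)-Roche ester (C7), chelation-controlled isopropenyl addition (C6) and directed hydroboration/B-alkyl Suzuki coupling (C5, C4–C3).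
- C8–C9 by allenylzinc addition of (S)-pent-3-yn-2-yl mesylate (C9 bought as (S)-but-3-yn-2-ol); the alkyne then becomes the (E)-vinyl iodide.
- West: C15 from (S)-3-bromo-2-methylpropan-1-ol; (Z)-C16=C17 by iodo-Wittig; two-carbon vinylogous formylation; the lactone ring is made second (allenylzinc addition of (R)-but-3-yn-2-yl mesylate, carboxylation, semi-hydrogenation/lactonisation).

Assumption: both enantiomers of Roche ester, but-3-yn-2-ol and 3-bromo-2-methylpropan-1-ol are catalogue materials; atoms are labelled C1 (aldehyde carbon) to C19 along the chain and C2′–C6′ in the lactone; the transient C8 carbinol is drawn as its major anti epimer.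

**Route**

Step 1
Reactants: 1 methyl (S)-3-hydroxy-2-methylpropanoate
Product: 2 methyl (S)-3-(benzyloxy)-2-methylpropanoate
Conditions: BnOC(=NH)CCl3 (1.2 equiv), TfOH (cat.), CH2Cl2/cyclohexane, 0 °C → rt
Reagents that add atoms: benzyl 2,2,2-trichloroacetimidate, N=C(OCc1ccccc1)C(Cl)(Cl)Cl
Why: Acid-catalysed imidate O-benzylation protects the primary alcohol without base, so the bought C7 stereocentre is not epimerised, and a benzyl ether (unlike p-methoxybenzyl) is not oxidised by the photocatalyst of step 6.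

Step 2
Reactants: 2 methyl (S)-3-(benzyloxy)-2-methylpropanoate
Product: 3 (S)-3-(benzyloxy)-2-methylpropanal
Conditions: iBu2AlH (1.05 equiv), CH2Cl2, −78 °C; then aq. KNaC4H4O6
Reagents that add atoms: none
Why: Partial ester reduction stops at the chelated tetrahedral aluminate at −78 °C and releases the aldehyde on work-up; it is used crude so the α-centre does not epimerise.

Step 3
Reactants: 3 (S)-3-(benzyloxy)-2-methylpropanal
Product: 4 (2S,3S)-1-(benzyloxy)-2,4-dimethylpent-4-en-3-ol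
Conditions: CH2=C(CH3)MgBr (1.5 equiv), MgBr2·OEt2 (2 equiv), CH2Cl2, −78 °C; then H2O
Reagents that add atoms: isopropenylmagnesium bromide, CC(=C)[Mg]Br
Why: Cram-chelate Grignard addition: magnesium bridges C=O and OBn and the nucleophile attacks anti to the α-methyl, setting C6 anti to C7 (expected about 5:1 or better; minor epimer removed by chromatography).

Step 4
Reactants: 5 1,1-diethoxybut-2-yne
Product: 7 (E)-1,1-diethoxy-3-iodobut-2-ene, via alkenylzirconocene 6 (not isolated)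
Conditions: Cp2Zr(H)Cl (1.3 equiv), THF, 40 °C; then I2, 0 °C
Reagents that add atoms: iodine, II
Why: syn-Hydrozirconation with a slight excess of hydride equilibrates zirconium onto the less hindered methyl-bearing alkyne carbon, and iodinolysis with retention gives the (E)-vinyl iodide.

Step 5
Reactants: 4 (2S,3S)-1-(benzyloxy)-2,4-dimethylpent-4-en-3-ol; 7 (E)-1,1-diethoxy-3-iodobut-2-ene
Product: 9 (2S,3R,4R,6E)-1-(benzyloxy)-8,8-diethoxy-2,4,6-trimethyloct-6-en-3-ol, via bis-borane adduct 8 (not isolated)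
Conditions: 9-BBN (2.2 equiv), THF, 0 °C → rt; then 7, PdCl2(dppf) (5 mol%), AsPh3 (5 mol%), 3 M aq. K3PO4, DMF, rt
Reagents that add atoms: none
Why: Still–Kishi-type substrate-directed hydroboration of the 1,1-disubstituted allylic alcohol (A1,3-strain model) puts the C5 methyl anti to the C6 oxygen (about 10:1 expected), and B-alkyl Suzuki–Miyaura coupling joins C4 to C3 with retention of the alkene geometry.

Step 6
Reactants: 9 (2S,3R,4R,6E)-1-(benzyloxy)-8,8-diethoxy-2,4,6-trimethyloct-6-en-3-ol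
Product: 10 (2R,4R,5R)-5-[(2S)-1-(benzyloxy)propan-2-yl]-2-(2,2-diethoxyethyl)-2,4-dimethyloxolane
Conditions: [Ir(dF(CF3)ppy)2(5,5′-d(CF3)bpy)]PF6 (2 mol%), Bu4P[(BuO)2PO2] (25 mol%), 2,4,6-iPr3C6H2SH (20 mol%), PhCF3, blue LEDs (450 nm), 25 °C, degassed
Reagents that add atoms: none
Why: Proposed new method: the excited iridium photocatalyst and the phosphate base homolyse the C6 O–H bond by concerted proton-coupled electron transfer, the alkoxy radical closes 5-exo onto the fully substituted alkene carbon C3 through a Beckwith–Houk chair in which the C6 side chain and C5 methyl are equatorial and the CH–acetal terminus takes the ring-like position (so CH2CH(OEt)2 ends trans to the C6 chain and cis to the C5 methyl, C3 = R), the acetal substituent on C2 disfavours the 6-endo mode, and the thiol reduces the C2 radical by H-atom transfer; the closest known reaction type is catalytic PCET hydroetherification of simple alkenols together with the 2,5-trans/2,4-cis selectivity rules of alkoxy-radical cyclisations, neither shown for attack at the tetrasubstituted carbon of a trisubstituted allylic-acetal alkene with substrate control of the new quaternary C–O centre.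

Step 7
Reactants: 10 (2R,4R,5R)-5-[(2S)-1-(benzyloxy)propan-2-yl]-2-(2,2-diethoxyethyl)-2,4-dimethyloxolane
Product: 11 (2S)-2-[(2R,3R,5R)-5-(2,2-diethoxyethyl)-3,5-dimethyloxolan-2-yl]propan-1-ol
Conditions: H2 (1 atm), Pd/C (10 wt%), EtOAc, rt
Reagents that add atoms: none
Why: Neutral hydrogenolysis cleaves only the benzyl ether; no alkene is present and the acetal and tetrahydrofuran are inert.

Step 8
Reactants: 11 (2S)-2-[(2R,3R,5R)-5-(2,2-diethoxyethyl)-3,5-dimethyloxolan-2-yl]propan-1-ol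
Product: 12 (2R)-2-[(2R,3R,5R)-5-(2,2-diethoxyethyl)-3,5-dimethyloxolan-2-yl]propanal
Conditions: DMP (1.3 equiv), pyridine, CH2Cl2, 0 °C → rt
Reagents that add atoms: none
Why: Buffered Dess–Martin oxidation gives the aldehyde without acid that would open the acetal; it is used at once so C7 does not epimerise.

Step 9
Reactants: 13 (S)-but-3-yn-2-ol
Product: 15 (S)-pent-3-yn-2-ol, via dilithio salt 14 (not isolated)
Conditions: LiNH2 (2.1 equiv), liq. NH3, −33 °C; CH3I (1.0 equiv); then H2O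
Reagents that add atoms: iodomethane, CI
Why: Alkylation of the alkoxide/acetylide dianion occurs at the far more nucleophilic acetylide carbon, and the carbinol stereocentre is not involved.

Step 10
Reactants: 15 (S)-pent-3-yn-2-ol
Product: 16 (S)-pent-3-yn-2-yl methanesulfonate
Conditions: CH3SO2Cl (1.2 equiv), Et3N (1.5 equiv), CH2Cl2, −78 °C
Reagents that add atoms: methanesulfonyl chloride, CS(=O)(=O)Cl
Why: O-Sulfonylation at low temperature activates the propargylic alcohol with retention and without ionisation.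

Step 11
Reactants: 12 (2R)-2-[(2R,3R,5R)-5-(2,2-diethoxyethyl)-3,5-dimethyloxolan-2-yl]propanal; 16 (S)-pent-3-yn-2-yl methanesulfonate
Product: 18 (2S,3R,4R)-2-[(2R,3R,5R)-5-(2,2-diethoxyethyl)-3,5-dimethyloxolan-2-yl]-4-methylhept-5-yn-3-ol, via allenylzinc 17 (not isolated)
Conditions: Pd(OAc)2 (5 mol%), PPh3 (5 mol%), Et2Zn (3 equiv), THF, −78 → −20 °C; then H2O
Reagents that add atoms: none
Why: Marshall–Tamaru propargylation: anti SN2′ oxidative addition of zerovalent palladium, transmetalation to zinc and cyclic SE2′ addition transfer the bought carbinol configuration to C9 with net inversion (C9 = R) and set the C8 carbinol anti; C8 is erased in step 22, so both C8 epimers converge.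

Step 12
Reactants: 18 (2S,3R,4R)-2-[(2R,3R,5R)-5-(2,2-diethoxyethyl)-3,5-dimethyloxolan-2-yl]-4-methylhept-5-yn-3-ol
Product: 20 (2S,3R,4R,5E)-2-[(2R,3R,5R)-5-(2,2-diethoxyethyl)-3,5-dimethyloxolan-2-yl]-6-iodo-4-methylhept-5-en-3-ol, via alkenylzirconocene 19 (not isolated)
Conditions: Cp2Zr(H)Cl (3.5 equiv, the first equivalent is consumed by the hydroxyl), THF, 45 °C; then I2, 0 °C
Reagents that add atoms: iodine, II
Why: syn-Hydrozirconation of the methyl alkyne places zirconium on the less hindered methyl-bearing carbon C11 (away from the branched C9) and iodinolysis with retention gives the (E)-trisubstituted vinyl iodide.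

Step 13
Reactants: 21 (S)-3-bromo-2-methylpropan-1-ol
Product: 22 (R)-2-methylpent-4-en-1-ol
Conditions: CH2=CHMgBr (3 equiv), Li2CuCl4 (5 mol%), THF, −20 °C → rt; then H2O
Reagents that add atoms: vinylmagnesium bromide, C=C[Mg]Br
Why: Kochi-type copper-catalysed Grignard cross-coupling at the primary bromide (the first equivalent of Grignard only deprotonates the alcohol) builds the allyl group; the C15 stereocentre is not touched (the descriptor changes by priority only).

Step 14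
Reactants: 22 (R)-2-methylpent-4-en-1-ol
Product: 23 (R)-2-methylpent-4-enal
Conditions: DMP (1.2 equiv), pyridine, CH2Cl2, 0 °C; filtered solution used directly
Reagents that add atoms: none
Why: Mild Dess–Martin oxidation gives the volatile, epimerisable aldehyde, which is carried on in solution.

Step 15
Reactants: 23 (R)-2-methylpent-4-enal
Product: 24 (3Z,5R)-3-iodo-5-methylocta-3,7-diene
Conditions: n-PrPPh3Br, n-BuLi, THF, 0 °C; I2, −78 °C; NaN(SiMe3)2, −20 °C; then 23, −78 → −20 °C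
Reagents that add atoms: propyltriphenylphosphonium bromide, CCC[P+](c1ccccc1)(c1ccccc1)c1ccccc1.[Br-]; iodine, II
Why: Stork–Zhao-type iodo-Wittig olefination with the α-iodo ylide is kinetically Z-selective, placing iodine cis to C15 so that the later C17–C18 bond is cis to C15.

Step 16
Reactants: 24 (3Z,5R)-3-iodo-5-methylocta-3,7-diene
Product: 27 (2E,4Z,6R)-4-ethyl-6-methylnona-2,4,8-trienal, via vinyllithium 25 (not isolated), via lithium aminoallyl alkoxide 26 (not isolated)
Conditions: t-BuLi (2.1 equiv), Et2O, −78 °C; Me2NCH=CHCHO (1.2 equiv), −78 → 0 °C; then 1 M HCl, THF, rt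
Reagents that add atoms: 3-(dimethylamino)acrolein, CN(C)/C=C/C=O
Why: Iodine–lithium exchange proceeds with retention, 1,2-addition to the vinylogous formamide and acid-induced loss of dimethylamine give the (E)-enal (vinylogous formylation), so the (2E,4Z)-dienal is formed in one operation without palladium.

Step 17
Reactants: 28 (R)-but-3-yn-2-ol
Product: 29 (R)-but-3-yn-2-yl methanesulfonate
Conditions: CH3SO2Cl (1.2 equiv), Et3N (1.5 equiv), CH2Cl2, −78 °C
Reagents that add atoms: methanesulfonyl chloride, CS(=O)(=O)Cl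
Why: O-Sulfonylation with retention prepares the chiral propargylic electrophile.

Step 18
Reactants: 27 (2E,4Z,6R)-4-ethyl-6-methylnona-2,4,8-trienal; 29 (R)-but-3-yn-2-yl methanesulfonate
Product: 31 (3S,4R,5E,7Z,9R)-7-ethyl-3,9-dimethyldodeca-5,7,11-trien-1-yn-4-ol, via allenylzinc 30 (not isolated)
Conditions: Pd(OAc)2 (5 mol%), PPh3 (5 mol%), Et2Zn (3 equiv), THF, −78 → −20 °C; then H2O
Reagents that add atoms: none
Why: Marshall–Tamaru propargylation adds 1,2 to the dienal; the bought centre becomes C5′ (S) by net inversion and the chair-like SE2′ transition state sets C6′ (R) anti to it, which is the trans relationship of the lactone.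

Step 19
Reactants: 31 (3S,4R,5E,7Z,9R)-7-ethyl-3,9-dimethyldodeca-5,7,11-trien-1-yn-4-ol
Product: 33 (4S,5R,6E,8Z,10R)-8-ethyl-5-hydroxy-4,10-dimethyltrideca-6,8,12-trien-2-ynoic acid, via dilithio salt 32 (not isolated)
Conditions: LiN(iPr)2 (2.2 equiv), THF, −78 °C; CO2 (gas); then 1 M HCl
Reagents that add atoms: carbon dioxide, O=C=O
Why: Carboxylation of the lithium acetylide gives the ynoic acid; the alkoxide carbonate reverts to the alcohol on acid work-up.

Step 20
Reactants: 33 (4S,5R,6E,8Z,10R)-8-ethyl-5-hydroxy-4,10-dimethyltrideca-6,8,12-trien-2-ynoic acid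
Product: 35 (5S,6R)-6-[(1E,3Z,5R)-3-ethyl-5-methylocta-1,3,7-trien-1-yl]-5-methyl-5,6-dihydro-2H-pyran-2-one, via cis-hydroxy acid 34 (not isolated)
Conditions: H2 (1 atm), Pd/CaCO3 poisoned with Pb(OAc)2 (Lindlar catalyst), quinoline, EtOAc, rt, stopped at 1 equiv H2; then PPTS (cat.), CH2Cl2, rt
Reagents that add atoms: none
Why: Lindlar semi-hydrogenation reduces the conjugated alkyne faster than any alkene and the resulting (Z)-5-hydroxy-2-enoic acid lactonises to the six-membered lactone with both stereocentres retained (trans-5,6).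

Step 21
Reactants: 20 (2S,3R,4R,5E)-2-[(2R,3R,5R)-5-(2,2-diethoxyethyl)-3,5-dimethyloxolan-2-yl]-6-iodo-4-methylhept-5-en-3-ol; 35 (5S,6R)-6-[(1E,3Z,5R)-3-ethyl-5-methylocta-1,3,7-trien-1-yl]-5-methyl-5,6-dihydro-2H-pyran-2-one
Product: 36 (5S,6R)-6-[(1E,3Z,5R,7E,9E,11R,12R,13S)-13-[(2R,3R,5R)-5-(2,2-diethoxyethyl)-3,5-dimethyloxolan-2-yl]-3-ethyl-12-hydroxy-5,9,11-trimethyltetradeca-1,3,7,9-tetraen-1-yl]-5-methyl-5,6-dihydro-2H-pyran-2-one
Conditions: Pd(OAc)2 (10 mol%), Bu4NCl (1 equiv), NaHCO3 (2.5 equiv), DMF, 40 °C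
Reagents that add atoms: none
Why: Jeffery-type Heck alkenylation: zerovalent palladium inserts into the (E)-vinyl iodide with retention, adds to the terminus of the only monosubstituted alkene and β-hydride elimination into conjugation gives the (E,E)-diene; no stereocentre is touched.

Step 22
Reactants: 36 (5S,6R)-6-[(1E,3Z,5R,7E,9E,11R,12R,13S)-13-[(2R,3R,5R)-5-(2,2-diethoxyethyl)-3,5-dimethyloxolan-2-yl]-3-ethyl-12-hydroxy-5,9,11-trimethyltetradeca-1,3,7,9-tetraen-1-yl]-5-methyl-5,6-dihydro-2H-pyran-2-one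
Product: 37 (5S,6R)-6-[(1E,3Z,5R,7E,9E,11R,13R)-13-[(2R,3R,5R)-5-(2,2-diethoxyethyl)-3,5-dimethyloxolan-2-yl]-3-ethyl-5,9,11-trimethyl-12-oxotetradeca-1,3,7,9-tetraen-1-yl]-5-methyl-5,6-dihydro-2H-pyran-2-one
Conditions: DMP (1.5 equiv), pyridine, CH2Cl2, 0 °C → rt
Reagents that add atoms: none
Why: Buffered Dess–Martin oxidation converts the C8 carbinol into the ketone under non-basic conditions that do not epimerise C7 or C9 or move the β,γ-alkene into conjugation.

Step 23
Reactants: 37 (5S,6R)-6-[(1E,3Z,5R,7E,9E,11R,13R)-13-[(2R,3R,5R)-5-(2,2-diethoxyethyl)-3,5-dimethyloxolan-2-yl]-3-ethyl-5,9,11-trimethyl-12-oxotetradeca-1,3,7,9-tetraen-1-yl]-5-methyl-5,6-dihydro-2H-pyran-2-one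
Product: 38 2-[(2R,4R,5R)-5-[(2R,4R,5E,7E,10R,11Z,13E)-12-ethyl-4,6,10-trimethyl-14-[(2R,3S)-3-methyl-6-oxo-3,6-dihydro-2H-pyran-2-yl]-3-oxotetradeca-5,7,11,13-tetraen-2-yl]-2,4-dimethyloxolan-2-yl]acetaldehyde
Conditions: PPTS (0.3 equiv), acetone/H2O (10:1), 40 °C
Reagents that add atoms: water, O
Why: Mild acid-catalysed acetal hydrolysis unmasks the C1 aldehyde last; the conditions are too weak to open the tetrahydrofuran by retro-oxa-Michael reaction or to epimerise the ketone α-centres.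

**Compound list**

1 | methyl (S)-3-hydroxy-2-methylpropanoate | COC(=O)[C@@H](C)CO | starting material
2 | methyl (S)-3-(benzyloxy)-2-methylpropanoate | COC(=O)[C@@H](C)COCc1ccccc1 | intermediate
3 | (S)-3-(benzyloxy)-2-methylpropanal | O=C[C@@H](C)COCc1ccccc1 | intermediate
4 | (2S,3S)-1-(benzyloxy)-2,4-dimethylpent-4-en-3-ol | C=C(C)[C@@H](O)[C@@H](C)COCc1ccccc1 | intermediate
5 | 1,1-diethoxybut-2-yne | CC#CC(OCC)OCC | starting material
6 | chlorobis(cyclopentadienyl)[(2E)-4,4-diethoxybut-2-en-2-yl]zirconium | C/C(=C\C(OCC)OCC)[Zr](Cl)(C1C=CC=C1)C1C=CC=C1 | intermediate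
7 | (E)-1,1-diethoxy-3-iodobut-2-ene | I/C(C)=C/C(OCC)OCC | intermediate
8 | 9-[(2R,3R,4S)-5-(benzyloxy)-3-(9-borabicyclo[3.3.1]nonan-9-yloxy)-2,4-dimethylpentyl]-9-borabicyclo[3.3.1]nonane | C([C@@H](C)[C@@H](OB1C2CCCC1CCC2)[C@@H](C)COCc1ccccc1)B1C2CCCC1CCC2 | intermediate
9 | (2S,3R,4R,6E)-1-(benzyloxy)-8,8-diethoxy-2,4,6-trimethyloct-6-en-3-ol | CCOC(OCC)/C=C(\C)C[C@@H](C)[C@@H](O)[C@@H](C)COCc1ccccc1 | intermediate
10 | (2R,4R,5R)-5-[(2S)-1-(benzyloxy)propan-2-yl]-2-(2,2-diethoxyethyl)-2,4-dimethyloxolane | CCOC(OCC)C[C@@]1(C)C[C@@H](C)[C@@H](O1)[C@@H](C)COCc1ccccc1 | intermediate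
11 | (2S)-2-[(2R,3R,5R)-5-(2,2-diethoxyethyl)-3,5-dimethyloxolan-2-yl]propan-1-ol | CCOC(OCC)C[C@@]1(C)C[C@@H](C)[C@@H](O1)[C@@H](C)CO | intermediate
12 | (2R)-2-[(2R,3R,5R)-5-(2,2-diethoxyethyl)-3,5-dimethyloxolan-2-yl]propanal | CCOC(OCC)C[C@@]1(C)C[C@@H](C)[C@@H](O1)[C@@H](C)C=O | intermediate
13 | (S)-but-3-yn-2-ol | C[C@H](O)C#C | starting material
14 | dilithium salt of (S)-but-3-yn-2-ol (O-lithio, C4-lithio) | [Li]C#C[C@H](C)O[Li] | intermediate
15 | (S)-pent-3-yn-2-ol | C[C@H](O)C#CC | intermediate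
16 | (S)-pent-3-yn-2-yl methanesulfonate | C[C@H](OS(C)(=O)=O)C#CC | intermediate
17 | (aR)-ethyl(penta-2,3-dien-2-yl)zinc | CC[Zn]C(C)=[C@]=C([H])C | intermediate
18 | (2S,3R,4R)-2-[(2R,3R,5R)-5-(2,2-diethoxyethyl)-3,5-dimethyloxolan-2-yl]-4-methylhept-5-yn-3-ol | CCOC(OCC)C[C@@]1(C)C[C@@H](C)[C@@H](O1)[C@@H](C)[C@H](O)[C@H](C)C#CC | intermediate
19 | O,C-bis[chlorobis(cyclopentadienyl)zirconium] adduct of 18 (zirconium on O3 and on C6 of the (5E)-heptenyl chain) | CCOC(OCC)C[C@@]1(C)C[C@@H](C)[C@@H](O1)[C@@H](C)[C@H](O[Zr](Cl)(C2C=CC=C2)C2C=CC=C2)[C@H](C)/C=C(\C)[Zr](Cl)(C2C=CC=C2)C2C=CC=C2 | intermediate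
20 | (2S,3R,4R,5E)-2-[(2R,3R,5R)-5-(2,2-diethoxyethyl)-3,5-dimethyloxolan-2-yl]-6-iodo-4-methylhept-5-en-3-ol | CCOC(OCC)C[C@@]1(C)C[C@@H](C)[C@@H](O1)[C@@H](C)[C@H](O)[C@H](C)/C=C(\C)I | intermediate
21 | (S)-3-bromo-2-methylpropan-1-ol | OC[C@H](C)CBr | starting material
22 | (R)-2-methylpent-4-en-1-ol | OC[C@H](C)CC=C | intermediate
23 | (R)-2-methylpent-4-enal | O=C[C@H](C)CC=C | intermediate
24 | (3Z,5R)-3-iodo-5-methylocta-3,7-diene | CC/C(I)=C/[C@H](C)CC=C | intermediate
25 | [(3E,5R)-5-methylocta-3,7-dien-3-yl]lithium (geometry of 24 retained) | CC/C([Li])=C/[C@H](C)CC=C | intermediate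
26 | lithium (1E,4Z,6R)-1-(dimethylamino)-4-ethyl-6-methylnona-1,4,8-trien-3-olate (C3 epimers) | CN(C)/C=C/C(O[Li])/C(CC)=C\[C@H](C)CC=C | intermediate
27 | (2E,4Z,6R)-4-ethyl-6-methylnona-2,4,8-trienal | O=C/C=C/C(CC)=C\[C@H](C)CC=C | intermediate
28 | (R)-but-3-yn-2-ol | C[C@@H](O)C#C | starting material
29 | (R)-but-3-yn-2-yl methanesulfonate | C[C@@H](OS(C)(=O)=O)C#C | intermediate
30 | (aS)-buta-1,2-dien-1-yl(ethyl)zinc | CC[Zn]C([H])=[C@@]=C([H])C | intermediate
31 | (3S,4R,5E,7Z,9R)-7-ethyl-3,9-dimethyldodeca-5,7,11-trien-1-yn-4-ol | C#C[C@H](C)[C@H](O)/C=C/C(CC)=C\[C@H](C)CC=C | intermediate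
32 | dilithium salt of 31 (O-lithio, C1-lithio) | [Li]C#C[C@H](C)[C@H](O[Li])/C=C/C(CC)=C\[C@H](C)CC=C | intermediate
33 | (4S,5R,6E,8Z,10R)-8-ethyl-5-hydroxy-4,10-dimethyltrideca-6,8,12-trien-2-ynoic acid | OC(=O)C#C[C@H](C)[C@H](O)/C=C/C(CC)=C\[C@H](C)CC=C | intermediate
34 | (2Z,4S,5R,6E,8Z,10R)-8-ethyl-5-hydroxy-4,10-dimethyltrideca-2,6,8,12-tetraenoic acid | OC(=O)/C=C\[C@H](C)[C@H](O)/C=C/C(CC)=C\[C@H](C)CC=C | intermediate
35 | (5S,6R)-6-[(1E,3Z,5R)-3-ethyl-5-methylocta-1,3,7-trien-1-yl]-5-methyl-5,6-dihydro-2H-pyran-2-one | O=C1C=C[C@H](C)[C@H](O1)/C=C/C(CC)=C\[C@H](C)CC=C | intermediate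
36 | (5S,6R)-6-[(1E,3Z,5R,7E,9E,11R,12R,13S)-13-[(2R,3R,5R)-5-(2,2-diethoxyethyl)-3,5-dimethyloxolan-2-yl]-3-ethyl-12-hydroxy-5,9,11-trimethyltetradeca-1,3,7,9-tetraen-1-yl]-5-methyl-5,6-dihydro-2H-pyran-2-one | CCC(=C/[C@H](C)C/C=C/C(C)=C/[C@@H](C)[C@@H](O)[C@H](C)[C@@H]1O[C@@](C)(CC(OCC)OCC)C[C@H]1C)/C=C/[C@H]1OC(=O)C=C[C@@H]1C | intermediate
37 | (5S,6R)-6-[(1E,3Z,5R,7E,9E,11R,13R)-13-[(2R,3R,5R)-5-(2,2-diethoxyethyl)-3,5-dimethyloxolan-2-yl]-3-ethyl-5,9,11-trimethyl-12-oxotetradeca-1,3,7,9-tetraen-1-yl]-5-methyl-5,6-dihydro-2H-pyran-2-one | CCC(=C/[C@H](C)C/C=C/C(C)=C/[C@@H](C)C(=O)[C@H](C)[C@@H]1O[C@@](C)(CC(OCC)OCC)C[C@H]1C)/C=C/[C@H]1OC(=O)C=C[C@@H]1C | intermediate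
38 | 2-[(2R,4R,5R)-5-[(2R,4R,5E,7E,10R,11Z,13E)-12-ethyl-4,6,10-trimethyl-14-[(2R,3S)-3-methyl-6-oxo-3,6-dihydro-2H-pyran-2-yl]-3-oxotetradeca-5,7,11,13-tetraen-2-yl]-2,4-dimethyloxolan-2-yl]acetaldehyde (CNP0166598.2) | CCC(=C/[C@H](C)C/C=C/C(C)=C/[C@@H](C)C(=O)[C@H](C)[C@@H]1O[C@@](C)(CC=O)C[C@H]1C)/C=C/[C@H]1OC(=O)C=C[C@@H]1C | target

**Step count and risks**

Total step count: 23. Longest linear sequence: 12 steps (steps 1, 2, 3, 5, 6, 7, 8, 11, 12, 21, 22, 23).

Three steps most likely to fail: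

Step 6 (the proposed new cyclisation). The risks are competing 6-endo closure, 1,6-hydrogen transfer from the benzylic CH2, and a low diastereomer ratio at the new quaternary centre C3. The fallback uses known polar chemistry, sets out from 9 and comes back at 10. Iodoetherification of 9 with N-iodosuccinimide and NaHCO3 in MeCN at 0 °C (Markovnikov 5-exo opening of the iodonium ion at the fully substituted carbon) gives (2R,4R,5R)-5-[(2S)-1-(benzyloxy)propan-2-yl]-2-(2,2-diethoxy-1-iodoethyl)-2,4-dimethyloxolane F1 as a mixture at the iodide carbon. Radical deiodination with Bu3SnH and AIBN in toluene at 80 °C then gives 10, with any C3 epimer separated at this stage.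

Step 15 (iodo-Wittig). The α-iodo ylide is unstable and yields with α-branched aldehydes are often modest, with variable Z/E ratio. The fallback sets out from 23 and comes back at 27, bypassing 24. Still–Gennari olefination of 23 with ethyl 2-[bis(2,2,2-trifluoroethoxy)phosphoryl]butanoate (KN(SiMe3)2, 18-crown-6, THF, −78 °C) gives ethyl (2Z,4R)-2-ethyl-4-methylhepta-2,6-dienoate F2. Reduction with iBu2AlH at −78 °C gives (2Z,4R)-2-ethyl-4-methylhepta-2,6-dien-1-ol F3, and Dess–Martin oxidation gives (2Z,4R)-2-ethyl-4-methylhepta-2,6-dienal F4. Wittig reaction of F4 with Ph3P=CHCHO in toluene at 60 °C then gives 27.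

Step 21 (Heck union). The risks are β-hydride elimination away from conjugation (skipped diene), insertion into the polyene, and ionisation of the dienyl lactone by zerovalent palladium. The fallback fixes the regiochemistry with boron; it sets out from 35 (coupling partner 20 unchanged) and comes back at 36. Cross-metathesis of the terminal alkene of 35 with vinylboronic acid pinacol ester (second-generation Hoveyda–Grubbs catalyst, CH2Cl2, 40 °C) gives (5S,6R)-6-[(1E,3Z,5R,7E)-3-ethyl-5-methyl-8-(4,4,5,5-tetramethyl-1,3,2-dioxaborolan-2-yl)octa-1,3,7-trien-1-yl]-5-methyl-5,6-dihydro-2H-pyran-2-one F5. Suzuki–Miyaura coupling of F5 with 20 (Pd(PPh3)4, TlOEt, THF/H2O, rt) then gives 36.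

Further compounds
F1 | step 6 | (2R,4R,5R)-5-[(2S)-1-(benzyloxy)propan-2-yl]-2-(2,2-diethoxy-1-iodoethyl)-2,4-dimethyloxolane | CCOC(OCC)C(I)[C@@]1(C)C[C@@H](C)[C@@H](O1)[C@@H](C)COCc1ccccc1
F2 | step 15 | ethyl (2Z,4R)-2-ethyl-4-methylhepta-2,6-dienoate | CCOC(=O)/C(CC)=C\[C@H](C)CC=C
F3 | step 15 | (2Z,4R)-2-ethyl-4-methylhepta-2,6-dien-1-ol | OC/C(CC)=C\[C@H](C)CC=C
F4 | step 15 | (2Z,4R)-2-ethyl-4-methylhepta-2,6-dienal | O=C/C(CC)=C\[C@H](C)CC=C
F5 | step 21 | (5S,6R)-6-[(1E,3Z,5R,7E)-3-ethyl-5-methyl-8-(4,4,5,5-tetramethyl-1,3,2-dioxaborolan-2-yl)octa-1,3,7-trien-1-yl]-5-methyl-5,6-dihydro-2H-pyran-2-one | O=C1C=C[C@H](C)[C@H](O1)/C=C/C(CC)=C\[C@H](C)C/C=C/B1OC(C)(C)C(C)(C)O1
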